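Everything rests on disconnecting the C2–C3 bond in the partly saturated ring of the dihydronaphthalene half (C1 carbinol, C2 acetyl-bearing CH, C3 methyl-bearing carbon, C4 olefinic CH). The key step exploits that C2 is the α-carbon of the acetyl ketone while C3=C4 is a styrene-type alkene on the adjoining benzene ring: C3/C4 are carried as an aryl-bound prop-1-ynyl group and C2 as the nucleophilic carbon of a (Z)-silyl enol ether on the C1 side chain. A gold-catalysed 6-endo-dig Conia-ene-type carbocyclisation closes the six-membered ring, creates C3=C4, unveils the acetyl group and sets C2 trans to the C1 oxygen in one operation. One propynyl salicylaldehyde feeds both halves, joined by Suzuki coupling before this ring closure.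

Key step: step 9

Remarks on the chemistry:
- Atom numbers used below are those of the 1,2-dihydronaphthalene half (C1–C4, C4a, C5–C8, C8a). The target is read as the trans-(1S,2R) isomer.
- The biaryl bond carries only one ortho substituent on each ring. It is taken as freely rotating and not as a stereogenic axis.
- TIPS = triisopropylsilyl, TBS = tert-butyldimethylsilyl.

Step 1
Reactants: 1 2-bromo-5-iodophenol; 2 propyne
Product: 3 2-bromo-5-(prop-1-yn-1-yl)phenol
Conditions: propyne (ca. 1 M in THF, 2 equiv), PdCl2(PPh3)2 (2 mol%), CuI (4 mol%), Et3N, THF, rt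
Reagents that add atoms: none
Why: Sonogashira coupling; zerovalent palladium inserts into the C–I bond much faster than into the C–Br bond at room temperature, so the bromide is kept as the later biaryl handle.

Step 2
Reactants: 3 2-bromo-5-(prop-1-yn-1-yl)phenol
Product: 5 3-bromo-2-hydroxy-6-(prop-1-yn-1-yl)benzaldehyde, via salicyl alcohol 4 (not isolated)
Conditions: MgCl2, Et3N, paraformaldehyde, MeCN, reflux; aq. HCl work-up
Reagents that add atoms: formaldehyde (used as paraformaldehyde), C=O
Why: Magnesium-mediated ortho-formylation of a phenol (Casnati–Skattebøl reaction): the magnesium phenoxide delivers formaldehyde to the only free ortho position and the benzylic alkoxide is oxidised to the aldehyde by hydride transfer to a second formaldehyde, while alkyne and bromide are inert.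

Step 3
Reactants: 5 3-bromo-2-hydroxy-6-(prop-1-yn-1-yl)benzaldehyde
Product: 6 3-bromo-6-(prop-1-yn-1-yl)-2-(triisopropylsilyloxy)benzaldehyde
Conditions: TIPSOTf (1.3 equiv), 2,6-lutidine, CH2Cl2, 0 °C to rt
Reagents that add atoms: triisopropylsilyl trifluoromethanesulfonate, CC(C)[Si](OS(=O)(=O)C(F)(F)F)(C(C)C)C(C)C
Why: Silylation of the hindered, hydrogen-bonded phenol with the silyl triflate; the TIPS ether prevents hemiketal formation with the ketone introduced next and is robust enough for the aqueous base of step 8.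

Step 4
Reactants: 6 3-bromo-6-(prop-1-yn-1-yl)-2-(triisopropylsilyloxy)benzaldehyde; 7 acetone
Product: 8 (4S)-4-[3-bromo-6-(prop-1-yn-1-yl)-2-(triisopropylsilyloxy)phenyl]-4-hydroxybutan-2-one
Conditions: D-proline (30 mol%), acetone/DMSO (1:4), rt
Reagents that add atoms: none
Why: Proline-catalysed direct aldol reaction (enamine catalysis): the acetone enamine of D-proline, guided by hydrogen bonding from its carboxylic acid, should add to the si face of the aldehyde and set C1 as (S); the enantiomeric purity is to be checked here and raised by recrystallisation if needed.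

Step 5
Reactants: 8 (4S)-4-[3-bromo-6-(prop-1-yn-1-yl)-2-(triisopropylsilyloxy)phenyl]-4-hydroxybutan-2-one
Product: 9 1-[3-bromo-6-(prop-1-yn-1-yl)-2-(triisopropylsilyloxy)phenyl]butane-1,3-dione
Conditions: Dess–Martin periodinane (1.5 equiv), CH2Cl2, rt
Reagents that add atoms: none
Why: Dess–Martin oxidation of the β-hydroxy ketone gives the enolised β-diketone under mild non-basic conditions that leave alkyne, aryl bromide and silyl ether untouched; the stereocentre is not needed in this branch.

Step 6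
Reactants: 9 1-[3-bromo-6-(prop-1-yn-1-yl)-2-(triisopropylsilyloxy)phenyl]butane-1,3-dione
Product: 11 1-[7-bromo-1-hydroxy-3-methyl-8-(triisopropylsilyloxy)naphthalen-2-yl]ethan-1-one, via keto tautomer 10 (not isolated)
Conditions: Ph3PAuNTf2 (5 mol%), CH2Cl2, rt
Reagents that add atoms: none
Why: Gold-catalysed Conia-ene reaction: the central carbon of the enolised β-diketone adds 6-endo-dig to the methyl-bearing carbon of the gold-activated aryl alkyne and the resulting 2H-naphthalen-1-one tautomerises to the hydrogen-bonded 1-naphthol, aromatisation driving the closure.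

Step 7
Reactants: 8 (4S)-4-[3-bromo-6-(prop-1-yn-1-yl)-2-(triisopropylsilyloxy)phenyl]-4-hydroxybutan-2-one
Product: 12 1-bromo-3-[(1S,2Z)-1,3-bis(tert-butyldimethylsilyloxy)but-2-en-1-yl]-4-(prop-1-yn-1-yl)-2-(triisopropylsilyloxy)benzene
Conditions: TBSOTf (2.5 equiv), Et3N (4 equiv), CH2Cl2, 0 °C to rt
Reagents that add atoms: tert-butyldimethylsilyl trifluoromethanesulfonate, CC(C)(C)[Si](C)(C)OS(=O)(=O)C(F)(F)F
Why: Soft enolisation with silyl triflate and amine: the carbinol is silylated and the ketone is converted, under equilibrating conditions, mainly into the more substituted (Z)-trisubstituted enol ether at C2 (thermodynamic isomer) without touching C1; any terminal enol ether is inert in step 9 and is recovered there as the ketone.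

Step 8
Reactants: 11 1-[7-bromo-1-hydroxy-3-methyl-8-(triisopropylsilyloxy)naphthalen-2-yl]ethan-1-one; 13 bis(pinacolato)diboron; 12 1-bromo-3-[(1S,2Z)-1,3-bis(tert-butyldimethylsilyloxy)but-2-en-1-yl]-4-(prop-1-yn-1-yl)-2-(triisopropylsilyloxy)benzene
Product: 15 1-[7-{3-[(1S,2Z)-1,3-bis(tert-butyldimethylsilyloxy)but-2-en-1-yl]-4-(prop-1-yn-1-yl)-2-(triisopropylsilyloxy)phenyl}-1-hydroxy-3-methyl-8-(triisopropylsilyloxy)naphthalen-2-yl]ethan-1-one, via pinacol boronate 14 (not isolated)
Conditions: a) 11, 13 (1.1 equiv), Pd(OAc)2 (3 mol%), SPhos (6 mol%), KOAc, dioxane, 80 °C; b) 12 (0.85 equiv), aq. K3PO4, 60 °C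
Reagents that add atoms: none
Why: One-pot Miyaura borylation and Suzuki–Miyaura coupling with a bulky biarylphosphine that tolerates one ortho substituent on each partner; 12 carries no acidic C–H bond or base-labile group, so the union is made before the base-sensitive β-silyloxy ketone exists.

Step 9
Reactants: 15 1-[7-{3-[(1S,2Z)-1,3-bis(tert-butyldimethylsilyloxy)but-2-en-1-yl]-4-(prop-1-yn-1-yl)-2-(triisopropylsilyloxy)phenyl}-1-hydroxy-3-methyl-8-(triisopropylsilyloxy)naphthalen-2-yl]ethan-1-one
Product: 16 1-[(1S,2R)-7-[7-acetyl-8-hydroxy-6-methyl-1-(triisopropylsilyloxy)naphthalen-2-yl]-1-(tert-butyldimethylsilyloxy)-3-methyl-8-(triisopropylsilyloxy)-1,2-dihydronaphthalen-2-yl]ethan-1-one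
Conditions: [JohnPhosAu(NCMe)]SbF6 (5 mol%), i-PrOH (3 equiv), CH2Cl2, 0 °C to rt
Reagents that add atoms: none
Why: Cationic monovalent gold coordinates the aryl alkyne and the enol ether carbon C2 attacks the methyl-bearing alkyne carbon C3 anti to gold, giving a vinyl-gold species at C4 and a silyloxocarbenium ion at the acetyl carbon; isopropanol takes the silyl group and protodeauration places hydrogen on C4. The closest known reaction type is the gold-catalysed Conia-ene-type carbocyclisation of silyl enol ethers onto alkynes, in its 6-endo-dig variant for arene-tethered enol ether–alkyne pairs. The six-membered carbocycle C1–C2–C3–C4–C4a–C8a closes in 6-endo-dig mode. The new stereocentre C2 is controlled by the C1 stereocentre: the C1–OTBS bond stands pseudoaxial to avoid the peri C8–OTIPS group, and the cis-forming arrangement would eclipse it with the silyloxy group of the (Z)-enol ether (allylic 1,3-strain), so the acetyl group should emerge trans to OTBS, which is also the more stable arrangement (both groups pseudoaxial, no allylic 1,2-strain with the C3 methyl). The step needs endo over exo closure and carbon over oxygen attack; the rigid benzene tether disfavours the strained 5-exo path to an alkylidene-indane, the bulky silyl groups keep the C1 oxygen from adding, and only the internal enol ether isomer can reach the alkyne.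

Step 10
Reactants: 16 1-[(1S,2R)-7-[7-acetyl-8-hydroxy-6-methyl-1-(triisopropylsilyloxy)naphthalen-2-yl]-1-(tert-butyldimethylsilyloxy)-3-methyl-8-(triisopropylsilyloxy)-1,2-dihydronaphthalen-2-yl]ethan-1-one
Product: 17 1-[(1S,2R)-7-(7-acetyl-1,8-dihydroxy-6-methylnaphthalen-2-yl)-1,8-dihydroxy-3-methyl-1,2-dihydronaphthalen-2-yl]ethan-1-one
Conditions: HF·pyridine, pyridine, THF, 0 °C to rt
Reagents that add atoms: none
Why: Fluoride-mediated cleavage of the two aryl TIPS ethers and the benzylic TBS ether in pyridine-buffered medium, which avoids both base (epimerisation at C2, β-elimination to the naphthalene) and strong acid (ionisation of the benzylic C1–O bond), so both stereocentres are retained.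

Compound list
1 | 2-bromo-5-iodophenol | Oc1cc(I)ccc1Br | starting material
2 | propyne | CC#C | starting material
3 | 2-bromo-5-(prop-1-yn-1-yl)phenol | CC#Cc1ccc(Br)c(O)c1 | intermediate
4 | 6-bromo-2-(hydroxymethyl)-3-(prop-1-yn-1-yl)phenol (salicyl alcohol, not isolated) | CC#Cc1ccc(Br)c(O)c1CO | intermediate
5 | 3-bromo-2-hydroxy-6-(prop-1-yn-1-yl)benzaldehyde | CC#Cc1ccc(Br)c(O)c1C=O | intermediate
6 | 3-bromo-6-(prop-1-yn-1-yl)-2-(triisopropylsilyloxy)benzaldehyde | CC#Cc1ccc(Br)c(O[Si](C(C)C)(C(C)C)C(C)C)c1C=O | intermediate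
7 | acetone | CC(C)=O | starting material
8 | (4S)-4-[3-bromo-6-(prop-1-yn-1-yl)-2-(triisopropylsilyloxy)phenyl]-4-hydroxybutan-2-one | CC(=O)C[C@H](O)c1c(C#CC)ccc(Br)c1O[Si](C(C)C)(C(C)C)C(C)C | intermediate
9 | 1-[3-bromo-6-(prop-1-yn-1-yl)-2-(triisopropylsilyloxy)phenyl]butane-1,3-dione | CC(=O)CC(=O)c1c(C#CC)ccc(Br)c1O[Si](C(C)C)(C(C)C)C(C)C | intermediate
10 | 2-acetyl-7-bromo-3-methyl-8-(triisopropylsilyloxy)naphthalen-1(2H)-one (keto tautomer, not isolated) | CC(=O)C1C(C)=Cc2ccc(Br)c(O[Si](C(C)C)(C(C)C)C(C)C)c2C1=O | intermediate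
11 | 1-[7-bromo-1-hydroxy-3-methyl-8-(triisopropylsilyloxy)naphthalen-2-yl]ethan-1-one | CC(=O)c1c(C)cc2ccc(Br)c(O[Si](C(C)C)(C(C)C)C(C)C)c2c1O | intermediate
12 | 1-bromo-3-[(1S,2Z)-1,3-bis(tert-butyldimethylsilyloxy)but-2-en-1-yl]-4-(prop-1-yn-1-yl)-2-(triisopropylsilyloxy)benzene | C/C(O[Si](C)(C)C(C)(C)C)=C/[C@H](O[Si](C)(C)C(C)(C)C)c1c(C#CC)ccc(Br)c1O[Si](C(C)C)(C(C)C)C(C)C | intermediate
13 | bis(pinacolato)diboron | CC1(C)OB(OC1(C)C)B1OC(C)(C)C(C)(C)O1 | starting material
14 | 1-[1-hydroxy-3-methyl-7-(4,4,5,5-tetramethyl-1,3,2-dioxaborolan-2-yl)-8-(triisopropylsilyloxy)naphthalen-2-yl]ethan-1-one (pinacol boronate, not isolated) | CC(=O)c1c(C)cc2ccc(B3OC(C)(C)C(C)(C)O3)c(O[Si](C(C)C)(C(C)C)C(C)C)c2c1O | intermediate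
15 | 1-[7-{3-[(1S,2Z)-1,3-bis(tert-butyldimethylsilyloxy)but-2-en-1-yl]-4-(prop-1-yn-1-yl)-2-(triisopropylsilyloxy)phenyl}-1-hydroxy-3-methyl-8-(triisopropylsilyloxy)naphthalen-2-yl]ethan-1-one | CC(=O)c1c(C)cc2ccc(-c3ccc(C#CC)c([C@@H](O[Si](C)(C)C(C)(C)C)/C=C(/C)O[Si](C)(C)C(C)(C)C)c3O[Si](C(C)C)(C(C)C)C(C)C)c(O[Si](C(C)C)(C(C)C)C(C)C)c2c1O | intermediate
16 | 1-[(1S,2R)-7-[7-acetyl-8-hydroxy-6-methyl-1-(triisopropylsilyloxy)naphthalen-2-yl]-1-(tert-butyldimethylsilyloxy)-3-methyl-8-(triisopropylsilyloxy)-1,2-dihydronaphthalen-2-yl]ethan-1-one | CC(=O)c1c(C)cc2ccc(-c3ccc4c(c3O[Si](C(C)C)(C(C)C)C(C)C)[C@@H](O[Si](C)(C)C(C)(C)C)[C@H](C(C)=O)C(C)=C4)c(O[Si](C(C)C)(C(C)C)C(C)C)c2c1O | intermediate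
17 | 1-[(1S,2R)-7-(7-acetyl-1,8-dihydroxy-6-methylnaphthalen-2-yl)-1,8-dihydroxy-3-methyl-1,2-dihydronaphthalen-2-yl]ethan-1-one (trans) | CC(=O)c1c(C)cc2ccc(-c3ccc4c(c3O)[C@@H](O)[C@H](C(C)=O)C(C)=C4)c(O)c2c1O | target

Total step count: 10 steps.
Longest linear sequence: 9 steps (steps 1, 2, 3, 4, 5, 6, 8, 9, 10).

Steps most likely to fail

1. Step 9 (key ring closure). The gold-bound alkyne may be diverted before the C2–C3 bond forms: the enol silyl group may be lost to the alcohol first, closure may occur through the aryl-bound alkyne carbon (5-exo), or the large biaryl may hold the catalyst unproductively, and the trans selectivity may erode. The fallback separates ring closure from fragment union. It sets out from 12, which is cyclised alone, where enol ether and alkyne are the only reactive groups, with [JohnPhosAu(NCMe)]SbF6 and i-PrOH or with platinum dichloride (PtCl2) in toluene. This should give the monomeric bromo dihydronaphthalene ketone 1-[(1S,2R)-7-bromo-1-(tert-butyldimethylsilyloxy)-3-methyl-8-(triisopropylsilyloxy)-1,2-dihydronaphthalen-2-yl]ethan-1-one F1, whose diastereomers can be separated at this stage. F1 is then joined with boronate 14 (made as in step 8) under anhydrous, mild Suzuki–Miyaura conditions (Pd(OAc)2, SPhos, powdered K3PO4, toluene, 40 °C), and the route is rejoined at 16.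

2. Step 7 (regiochemistry of enolisation). Enolisation may run toward the methyl group and give the terminal enol ether, which cannot close a six-membered ring, and the Lewis-acidic silyl triflate may ionise the benzylic C1–O bond. The fallback uses a nucleophile with only one enolisable position and sets out from aldehyde 6.
   - Aldol: Mukaiyama aldol addition of 1-(ethylsulfanyl)-1-(trimethylsilyloxy)ethene, promoted by Sn(OTf)2 (divalent tin), Bu3SnF and the enantiomer of 1-methyl-2-[(1-naphthylamino)methyl]pyrrolidine that delivers the (S)-alcohol, should give the thioester aldol S-ethyl (3S)-3-[3-bromo-6-(prop-1-yn-1-yl)-2-(triisopropylsilyloxy)phenyl]-3-hydroxypropanethioate F2.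
   - Silylation: TBSOTf and Et3N convert it into the bis-silyl ketene S,O-acetal (1S)-configured 1-bromo-3-[1,3-bis(tert-butyldimethylsilyloxy)-3-(ethylsulfanyl)prop-2-en-1-yl]-4-(prop-1-yn-1-yl)-2-(triisopropylsilyloxy)benzene F3; either double-bond geometry serves.
   - Coupling: Suzuki–Miyaura coupling with boronate 14 as in step 8 gives the biaryl ketene acetal F4.
   - Ring closure: the gold-catalysed closure of step 9 gives the cyclised thioester S-ethyl (1S,2R)-7-[7-acetyl-8-hydroxy-6-methyl-1-(triisopropylsilyloxy)naphthalen-2-yl]-1-(tert-butyldimethylsilyloxy)-3-methyl-8-(triisopropylsilyloxy)-1,2-dihydronaphthalene-2-carbothioate F5.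
   - Return: Fukuyama coupling with methylzinc iodide (MeZnI) and PdCl2(PPh3)2 in toluene turns the thioester into the methyl ketone and rejoins the route at 16.

3. Step 8 (fragment union). Transmetalation between two ortho-silyloxy partners may be slow, so that protodeboronation of 14 or hydrolysis of the enol ether of 12 under aqueous base competes. The fallback makes the biaryl bond at the aldehyde stage, where the partner is robust and can be heated. It sets out from boronate 14 and bromo aldehyde 6 (Pd(OAc)2, SPhos, aq. K3PO4, dioxane, 80 °C), which should give the biaryl aldehyde 3-[7-acetyl-8-hydroxy-6-methyl-1-(triisopropylsilyloxy)naphthalen-2-yl]-6-(prop-1-yn-1-yl)-2-(triisopropylsilyloxy)benzaldehyde F6. The D-proline aldol reaction with acetone as in step 4 then gives the biaryl aldol 1-[7-{3-[(1S)-1-hydroxy-3-oxobutyl]-4-(prop-1-yn-1-yl)-2-(triisopropylsilyloxy)phenyl}-1-hydroxy-3-methyl-8-(triisopropylsilyloxy)naphthalen-2-yl]ethan-1-one F7. Silylation with TBSOTf (2.2 equiv) and Et3N at −78 to 0 °C returns the route at 15; the hydrogen-bonded, peri-hindered naphthol and its acetyl group should react more slowly, and any extra silyl group would be lost in step 10.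

Further compounds
F1 | step 9 | 1-[(1S,2R)-7-bromo-1-(tert-butyldimethylsilyloxy)-3-methyl-8-(triisopropylsilyloxy)-1,2-dihydronaphthalen-2-yl]ethan-1-one | Brc1ccc2c(c1O[Si](C(C)C)(C(C)C)C(C)C)[C@@H](O[Si](C)(C)C(C)(C)C)[C@H](C(C)=O)C(C)=C2
F2 | step 7 | S-ethyl (3S)-3-[3-bromo-6-(prop-1-yn-1-yl)-2-(triisopropylsilyloxy)phenyl]-3-hydroxypropanethioate | CCSC(=O)C[C@H](O)c1c(C#CC)ccc(Br)c1O[Si](C(C)C)(C(C)C)C(C)C
F3 | step 7 | 1-bromo-3-[(1S)-1,3-bis(tert-butyldimethylsilyloxy)-3-(ethylsulfanyl)prop-2-en-1-yl]-4-(prop-1-yn-1-yl)-2-(triisopropylsilyloxy)benzene | CCSC(O[Si](C)(C)C(C)(C)C)=C[C@H](O[Si](C)(C)C(C)(C)C)c1c(C#CC)ccc(Br)c1O[Si](C(C)C)(C(C)C)C(C)C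
F4 | step 7 | 1-[7-{3-[(1S)-1,3-bis(tert-butyldimethylsilyloxy)-3-(ethylsulfanyl)prop-2-en-1-yl]-4-(prop-1-yn-1-yl)-2-(triisopropylsilyloxy)phenyl}-1-hydroxy-3-methyl-8-(triisopropylsilyloxy)naphthalen-2-yl]ethan-1-one | CC(=O)c1c(C)cc2ccc(-c3ccc(C#CC)c([C@@H](O[Si](C)(C)C(C)(C)C)C=C(SCC)O[Si](C)(C)C(C)(C)C)c3O[Si](C(C)C)(C(C)C)C(C)C)c(O[Si](C(C)C)(C(C)C)C(C)C)c2c1O
F5 | step 7 | S-ethyl (1S,2R)-7-[7-acetyl-8-hydroxy-6-methyl-1-(triisopropylsilyloxy)naphthalen-2-yl]-1-(tert-butyldimethylsilyloxy)-3-methyl-8-(triisopropylsilyloxy)-1,2-dihydronaphthalene-2-carbothioate | CC(=O)c1c(C)cc2ccc(-c3ccc4c(c3O[Si](C(C)C)(C(C)C)C(C)C)[C@@H](O[Si](C)(C)C(C)(C)C)[C@H](C(=O)SCC)C(C)=C4)c(O[Si](C(C)C)(C(C)C)C(C)C)c2c1O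
F6 | step 8 | 3-[7-acetyl-8-hydroxy-6-methyl-1-(triisopropylsilyloxy)naphthalen-2-yl]-6-(prop-1-yn-1-yl)-2-(triisopropylsilyloxy)benzaldehyde | CC(=O)c1c(C)cc2ccc(-c3ccc(C#CC)c(C=O)c3O[Si](C(C)C)(C(C)C)C(C)C)c(O[Si](C(C)C)(C(C)C)C(C)C)c2c1O
F7 | step 8 | 1-[7-{3-[(1S)-1-hydroxy-3-oxobutyl]-4-(prop-1-yn-1-yl)-2-(triisopropylsilyloxy)phenyl}-1-hydroxy-3-methyl-8-(triisopropylsilyloxy)naphthalen-2-yl]ethan-1-one | CC(=O)C[C@H](O)c1c(C#CC)ccc(-c2ccc3cc(C)c(C(C)=O)c(O)c3c2O[Si](C(C)C)(C(C)C)C(C)C)c1O[Si](C(C)C)(C(C)C)C(C)C
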